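**The constants.** The constants showed me first that in the flask the impurity would catch the free catalyst as it appeared, because capture at 2.76 s⁻¹ stood well above release at 0.059 s⁻¹ and far above decay at 4.2 × 10⁻⁵ s⁻¹.

    precatalyst → free catalyst (k1 = 0.059 s⁻¹)
    free catalyst + impurity → spent catalyst A (k2 = 12000 M⁻¹ s⁻¹)
    isomer of the product + free catalyst ⇌ substrate + free catalyst, rate k3*[free catalyst]*[isomer of the product] forward; the back reaction follows from the equilibrium constant (k3 = 43 M⁻¹ s⁻¹)
    free catalyst → spent catalyst B (k4 = 4.2 × 10⁻⁵ s⁻¹)
    substrate + free catalyst ⇌ target + free catalyst, rate k5*[substrate]*[free catalyst] forward; the back reaction follows from the equilibrium constant (K5 = 2.4, k5 = 110 M⁻¹ s⁻¹)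
    target + free catalyst ⇌ isomer of the product + free catalyst, rate k6*[free catalyst]*[target] forward; the back reaction follows from the equilibrium constant (K6 = 0.98, k6 = 370 M⁻¹ s⁻¹)

substrate 0.25 M; precatalyst 0.1 mol%; impurity 0.23 mM; time 3.0 h

1. the state of affairs at 3.0 h: stopped, and by what, or still going (it is still moving / forward and back rates have come level / no working catalyst is left / all of the substrate has reacted)
2. how much target there is at 3.0 h, in percent of the substrate charged

**Surplus catalyst.** I took that capture as complete. The flask charged 0.250 mM of catalyst against 0.23 mM of impurity, so I reckoned with 0.0200 mM of surplus catalyst, the charge minus the impurity.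

**From above.** I set target's ceiling at its equilibrium share, since target, substrate and isomer of the product stand as 2.4 to 1 to 2.35 at equilibrium, which gives 41.7%.

**From below.** I let the surplus decay for the whole run, down to a floor of 0.0127 mM. Even there the pseudo-first-order loss of substrate toward target, forward step alone, has a time of 0.199 h, far short of 3.0 h. That makes 15.1 such times, so my lower estimate is 41.7% and the bracket closes on the ceiling.

**Forecast and truth.** The forecast said forward and back rates have come level, with target at 41.7% (range 41% to 42.4%), since “the mixture fully equilibrates”, which puts it inside my bracket. The simulation of the flask gave forward and back rates have come level, with target at 41.7%.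

**Neighbouring flask.** In the flask, free catalyst read 7.66% of the charge at 0.300 h, against 7.65% for the surplus decayed to that moment. The neighbour charged with 0.04 mol% of precatalyst holds 0.100 mM of catalyst against the same impurity, so its surplus comes out at −0.130 mM, and the reckoning leaves 56.5% of the impurity over and no free catalyst standing at the end. At 3.00 h that neighbour read impurity 56.5% of its own charge, free catalyst 0%, substrate 99.0% and target 0.520%.

All constants come from no measurement; the result is computed.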